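Rings and locants: A = resorcinol ring; B = central ring of the 9,10-dihydrophenanthrene A–B–C; C = monohydroxy ring; D and F = fused and pendant catechols; E = seven-membered ring. C–E–D is numbered as dibenzo[a,d][7]annulene (C-5 = CH shared by B and E, C-10 = CH bearing F; the target is 5R,10S).
Enabling feature: the only OH of ring C (C-2) is para to C-4a, which carries C-5, and meta to the biaryl carbon C-4; the ring A biaryl carbon is ortho/para to two oxygens. This is the imprint of a para-spirodienone that has undergone a 1,2-aryl (dienone–phenol) shift.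
Cuts, backwards: six O–CH3; ring B contracted to the five-membered ring of spiro[4.5]dienone 18, then opened at C-4a–ring A (phenol 17); the C-5 benzyl group (alkene 16, ketone 12); C-10–H (enone 11); acyl bond C-5–C-5a of ring E (acid 9); two C-10–aryl bonds (ester 3).
Forward order: ring C ester → triarylethylene with two identical 3,4-dimethoxyphenyl groups (no stereocentre) → ring E by Friedel–Crafts acylation (one aryl becomes ring D, the other ring F) → ring A benzylidene → 17 → ring B by oxidative spirocyclisation and ring expansion → demethylation.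
Stereochemistry: C-10 from iridium-catalysed asymmetric hydrogenation of achiral enone 11; C-5 from hydrogenation of 16 anti to the C-10 aryl (5-H/10-H cis); the key step touches neither centre.

Key step: step 9

Remark: the seven-membered ring of 11–17 is assumed to adopt the boat form usual for 5H-dibenzo[a,d][7]annulenes; the facial argument of step 8 rests on it.

Step 1
Reactants: 1 3-hydroxyphenylacetic acid
Product: 2 benzyl [3-(benzyloxy)phenyl]acetate
Conditions: BnBr (2.3 equiv), K2CO3, DMF, 60 °C
Reagents that add atoms: benzyl bromide, BrCc1ccccc1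
Why: Williamson-type alkylation of the phenoxide and of the carboxylate under K2CO3 gives in one operation the benzyl ether that is later removed in the hydrogenation of step 8 and the ester needed for the double Grignard addition.

Step 2
Reactants: 2 benzyl [3-(benzyloxy)phenyl]acetate
Product: 3 benzyl [5-(benzyloxy)-2-bromophenyl]acetate
Conditions: NBS (1.05 equiv), MeCN, 0 → 25 °C, dark
Reagents that add atoms: N-bromosuccinimide, O=C1CCC(=O)N1Br
Why: Electrophilic aromatic bromination goes para to the benzyloxy group (ortho to the acetate arm), the established site for 3-alkoxyphenylacetates, and places the handle for the later carbonyl carbon C-5 on the future C-4a.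

Step 3
Reactants: 3 benzyl [5-(benzyloxy)-2-bromophenyl]acetate; 4 3,4-dimethoxyphenylmagnesium bromide (2.5 equiv)
Product: 7 4-(benzyloxy)-1-bromo-2-[2,2-bis(3,4-dimethoxyphenyl)ethenyl]benzene, via ketone 5 (not isolated), via tertiary alcohol 6 (not isolated)
Conditions: THF, 0 → 25 °C; H2O; then TsOH·H2O (5 mol%), PhMe, 80 °C
Reagents that add atoms: none
Why: Double Grignard addition to the ester followed by acid-catalysed E1 dehydration through the doubly aryl-stabilised tertiary cation gives the triarylethylene, and since the two new aryl groups are identical no stereocentre or alkene isomer arises.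

Step 4
Reactants: 7 4-(benzyloxy)-1-bromo-2-[2,2-bis(3,4-dimethoxyphenyl)ethenyl]benzene
Product: 9 4-(benzyloxy)-2-[2,2-bis(3,4-dimethoxyphenyl)ethenyl]benzoic acid, via aryllithium 8 (not isolated)
Conditions: n-BuLi (1.05 equiv), THF, −78 °C, 10 min; CO2; aq HCl
Reagents that add atoms: carbon dioxide, O=C=O
Why: Bromine–lithium exchange at −78 °C outruns carbolithiation of the electron-rich trisubstituted alkene, and the aryllithium is trapped by CO2 (carboxylation).

Step 5
Reactants: 9 4-(benzyloxy)-2-[2,2-bis(3,4-dimethoxyphenyl)ethenyl]benzoic acid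
Product: 11 2-(benzyloxy)-10-(3,4-dimethoxyphenyl)-7,8-dimethoxy-5H-dibenzo[a,d][7]annulen-5-one, via acyl chloride 10 (not isolated)
Conditions: (COCl)2 (1.1 equiv), DMF (cat.), CH2Cl2, 0 °C; then SnCl4 (1.1 equiv), −78 → −20 °C
Reagents that add atoms: none
Why: Intramolecular Friedel–Crafts acylation closes seven-membered ring E onto the dimethoxyphenyl group held cis across the double bond, at its position para to a methoxy group; because the two aryl groups are identical, either choice gives the same achiral enone, one aryl becoming ring D and the other ring F.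

Step 6
Reactants: 11 2-(benzyloxy)-10-(3,4-dimethoxyphenyl)-7,8-dimethoxy-5H-dibenzo[a,d][7]annulen-5-one
Product: 12 (10S)-2-(benzyloxy)-10-(3,4-dimethoxyphenyl)-7,8-dimethoxy-10,11-dihydro-5H-dibenzo[a,d][7]annulen-5-one
Conditions: H2 (50 bar), [Ir(cod)(L)][B(C6H3(CF3)2)4] (2 mol%; cod = cycloocta-1,5-diene, L = 4-tert-butyl-2-[2-(diphenylphosphanyl)phenyl]-4,5-dihydrooxazole, antipode selected for 10S), CH2Cl2, 25 °C
Reagents that add atoms: none
Why: Iridium N,P-ligand catalysed asymmetric hydrogenation of a trisubstituted aryl alkene whose geometry is locked by the ring, so that enantioface selection by the chiral catalyst alone sets C-10 (S), while the diaryl ketone and the benzyl ether are inert to this catalyst.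

Step 7
Reactants: 12 (10S)-2-(benzyloxy)-10-(3,4-dimethoxyphenyl)-7,8-dimethoxy-10,11-dihydro-5H-dibenzo[a,d][7]annulen-5-one; 13 3,5-dimethoxybenzyl chloride
Product: 16 (10S)-2-(benzyloxy)-5-(3,5-dimethoxybenzylidene)-10-(3,4-dimethoxyphenyl)-7,8-dimethoxy-10,11-dihydro-5H-dibenzo[a,d][7]annulene (E/Z mixture), via Grignard reagent 14 (not isolated), via tertiary alcohol 15 (not isolated)
Conditions: 13, Mg, THF, 0 °C; add 12, −78 → 0 °C; H2O; then methyl N-(triethylammoniosulfonyl)carbamate (inner salt), PhMe, 50 °C
Reagents that add atoms: none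
Why: Grignard addition of the benzylmagnesium chloride to the diaryl ketone, followed by syn elimination of the tertiary alcohol through its sulfamate ester under non-acidic conditions (so that a C-5 cation cannot be trapped by ring F), gives the exocyclic triaryl alkene without touching C-10.

Step 8
Reactants: 16 (10S)-2-(benzyloxy)-5-(3,5-dimethoxybenzylidene)-10-(3,4-dimethoxyphenyl)-7,8-dimethoxy-10,11-dihydro-5H-dibenzo[a,d][7]annulene
Product: 17 (5S,10S)-5-(3,5-dimethoxybenzyl)-10-(3,4-dimethoxyphenyl)-7,8-dimethoxy-10,11-dihydro-5H-dibenzo[a,d][7]annulen-2-ol (5-H cis to 10-H)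
Conditions: H2 (3 bar), 10% Pd/C, EtOAc–EtOH, 25 °C
Reagents that add atoms: none
Why: Heterogeneous syn hydrogenation on Pd, which in the same operation hydrogenolyses the benzyl ether, can reach the exocyclic alkene only from the convex face of the boat-shaped seven-membered ring, and that face is open only in the boat that holds the C-10 aryl pseudo-equatorial, so hydrogen should be delivered anti to that aryl and set C-5 with 5-H cis to 10-H (5S).

Step 9
Reactants: 17 (5S,10S)-5-(3,5-dimethoxybenzyl)-10-(3,4-dimethoxyphenyl)-7,8-dimethoxy-10,11-dihydro-5H-dibenzo[a,d][7]annulen-2-ol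
Product: 19 (5R,10S)-hexa-O-methyl ether of target 20 with free ring C hydroxyl, via spirodienone 18 (not isolated)
Conditions: PhI(OCOCF3)2 (1.05 equiv), (CF3)2CHOH–CH2Cl2, −40 °C; then BF3·OEt2 (0.3 equiv), −40 → 0 °C
Reagents that add atoms: none
Why: The phenol exchanges onto trivalent iodine and, as PhI departs, the ring A carbon ortho to its CH2 (ortho and para to the two methoxy groups) attacks C-4a, the carbon para to the phenolic oxygen, to give spiro[4.5]dienone 18; BF3 then activates the dienone and the same ring A carbon shifts from C-4a to the neighbouring unsubstituted C-4, after which loss of H-4 rearomatises ring C, so that the five-membered carbocycle is enlarged to six-membered ring B and the biaryl bond ends meta to the ring C hydroxyl. The closest known reaction types are the hypervalent-iodine para-spirocyclisation of 4-(2-arylethyl)phenols and the acid-mediated dienone–phenol rearrangement of the resulting spiro[4.5]dienones, as in the proaporphine-to-aporphine change. The spiro ring closes by 5-exo-trig ipso attack of the arene on the oxidised phenol, and ring B is not closed directly but arises from that ring by the 1,2-aryl shift. No stereocentre is created in the product: the transient spiro carbon is fixed by the cis fusion that ring E enforces, and C-5 and C-10 are neither ionised nor deprotonated, so 5S,10S of 17 becomes 5R,10S of 19 by a change of descriptor only (C-4 gains a carbon substituent). The step needs para ipso attack by ring A rather than ortho attack by ring F or oxidation of the dimethoxyarenes, which the free phenol (the only group that binds iodine), the large para coefficient of the oxidised phenol, the doubly activated ring A carbon and the favourable five-membered closure should secure. It also needs migration of the aryl carbon to C-4 rather than migration or heterolysis of the C-4a–C-5 bond (which would scramble C-5) or a shift to C-11a, which the phenonium-type stabilisation of the 2,4-dimethoxyphenyl migrating group, the hydrogen on C-4 that alone allows aromatisation, and the eight-membered ring that a C-5 shift would cost should secure.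

Step 10
Reactants: 19 (5R,10S)-hexa-O-methyl ether of target 20 with free ring C hydroxyl
Product: 20 target CNP0306974.1 (5R,10S)
Conditions: BBr3 (12 equiv), CH2Cl2, −78 → 25 °C; then H2O
Reagents that add atoms: none
Why: BBr3 cleaves all six aryl methyl ethers by Lewis acid activation and bromide SN2 attack on methyl, conditions under which the doubly benzylic C-5 and C-10 should not be ionised.

Compound list
1 | 3-hydroxyphenylacetic acid | OC(=O)Cc1cccc(O)c1 | starting material
2 | benzyl [3-(benzyloxy)phenyl]acetate | O=C(Cc1cccc(OCc2ccccc2)c1)OCc1ccccc1 | intermediate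
3 | benzyl [5-(benzyloxy)-2-bromophenyl]acetate | O=C(Cc1cc(OCc2ccccc2)ccc1Br)OCc1ccccc1 | intermediate
4 | 3,4-dimethoxyphenylmagnesium bromide (THF solution) | COc1ccc([Mg]Br)cc1OC | starting material
5 | 2-[5-(benzyloxy)-2-bromophenyl]-1-(3,4-dimethoxyphenyl)ethan-1-one | O=C(Cc1cc(OCc2ccccc2)ccc1Br)c1ccc(OC)c(OC)c1 | intermediate (not isolated)
6 | 2-[5-(benzyloxy)-2-bromophenyl]-1,1-bis(3,4-dimethoxyphenyl)ethan-1-ol | OC(Cc1cc(OCc2ccccc2)ccc1Br)(c1ccc(OC)c(OC)c1)c1ccc(OC)c(OC)c1 | intermediate (not isolated)
7 | 4-(benzyloxy)-1-bromo-2-[2,2-bis(3,4-dimethoxyphenyl)ethenyl]benzene | Brc1ccc(OCc2ccccc2)cc1C=C(c1ccc(OC)c(OC)c1)c1ccc(OC)c(OC)c1 | intermediate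
8 | {4-(benzyloxy)-2-[2,2-bis(3,4-dimethoxyphenyl)ethenyl]phenyl}lithium | [Li]c1ccc(OCc2ccccc2)cc1C=C(c1ccc(OC)c(OC)c1)c1ccc(OC)c(OC)c1 | intermediate (not isolated)
9 | 4-(benzyloxy)-2-[2,2-bis(3,4-dimethoxyphenyl)ethenyl]benzoic acid | OC(=O)c1ccc(OCc2ccccc2)cc1C=C(c1ccc(OC)c(OC)c1)c1ccc(OC)c(OC)c1 | intermediate
10 | 4-(benzyloxy)-2-[2,2-bis(3,4-dimethoxyphenyl)ethenyl]benzoyl chloride | O=C(Cl)c1ccc(OCc2ccccc2)cc1C=C(c1ccc(OC)c(OC)c1)c1ccc(OC)c(OC)c1 | intermediate (not isolated)
11 | 2-(benzyloxy)-10-(3,4-dimethoxyphenyl)-7,8-dimethoxy-5H-dibenzo[a,d][7]annulen-5-one | O=C1c2cc(OC)c(OC)cc2C(c2ccc(OC)c(OC)c2)=Cc2cc(OCc3ccccc3)ccc21 | intermediate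
12 | (10S)-2-(benzyloxy)-10-(3,4-dimethoxyphenyl)-7,8-dimethoxy-10,11-dihydro-5H-dibenzo[a,d][7]annulen-5-one | O=C1c2cc(OC)c(OC)cc2[C@H](c2ccc(OC)c(OC)c2)Cc2cc(OCc3ccccc3)ccc21 | intermediate
13 | 3,5-dimethoxybenzyl chloride | COc1cc(CCl)cc(OC)c1 | starting material
14 | 3,5-dimethoxybenzylmagnesium chloride | COc1cc(C[Mg]Cl)cc(OC)c1 | intermediate (not isolated)
15 | (10S)-2-(benzyloxy)-5-(3,5-dimethoxybenzyl)-10-(3,4-dimethoxyphenyl)-7,8-dimethoxy-10,11-dihydro-5H-dibenzo[a,d][7]annulen-5-ol (both C-5 epimers) | OC1(Cc2cc(OC)cc(OC)c2)c2cc(OC)c(OC)cc2[C@H](c2ccc(OC)c(OC)c2)Cc2cc(OCc3ccccc3)ccc21 | intermediate (not isolated)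
16 | (10S)-2-(benzyloxy)-5-(3,5-dimethoxybenzylidene)-10-(3,4-dimethoxyphenyl)-7,8-dimethoxy-10,11-dihydro-5H-dibenzo[a,d][7]annulene (E/Z mixture) | COc1cc(OC)cc(c1)C=C1c2cc(OC)c(OC)cc2[C@H](c2ccc(OC)c(OC)c2)Cc2cc(OCc3ccccc3)ccc21 | intermediate
17 | (5S,10S)-5-(3,5-dimethoxybenzyl)-10-(3,4-dimethoxyphenyl)-7,8-dimethoxy-10,11-dihydro-5H-dibenzo[a,d][7]annulen-2-ol (5-H cis to 10-H) | COc1cc(OC)cc(c1)C[C@@H]1c2cc(OC)c(OC)cc2[C@H](c2ccc(OC)c(OC)c2)Cc2cc(O)ccc21 | intermediate
18 | (5R,10S)-spirodienone: ring C of 17 as a cyclohexa-2,5-dien-1-one (C-2 carbonyl) whose C-4a is a spiro carbon also bonded to the ring A carbon ortho to the CH2 (five-membered ring C-4a/C-5/CH2/two ring A carbons), ring A bonded on the face of ring C that carries ring D (cis-fused to ring E) | COc1cc(OC)c2c(c1)C[C@@H]1c3cc(OC)c(OC)cc3[C@H](c3ccc(OC)c(OC)c3)CC3=CC(=O)C=C[C@@]213 | intermediate (not isolated)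
19 | (5R,10S)-hexa-O-methyl ether of the target: 17 with an added bond from C-4 to the ring A carbon ortho to the CH2 (ring B), OCH3 on rings A, D and F, free OH on ring C | COc1cc(OC)c2c(c1)C[C@@H]1c3cc(OC)c(OC)cc3[C@H](c3ccc(OC)c(OC)c3)Cc3cc(O)cc-2c31 | intermediate
20 | CNP0306974.1, (5R,10S) pentacyclic heptaphenol | Oc1cc(O)c2c(c1)C[C@@H]1c3cc(O)c(O)cc3[C@H](c3ccc(O)c(O)c3)Cc3cc(O)cc-2c31 | target

Total step count: 10. Longest linear sequence: 10 steps (from 1; 4 and 13 enter as reagent-like fragments).

Steps most likely to fail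

Step 9. The oxidised phenol may be captured at its ortho carbon by ring F (a six-membered biaryl closure), or the dimethoxyarenes may be oxidised, instead of para ipso attack by ring A. The fallback sets out from 17 and comes back at 19, forming the same spiro bond without an oxidant. Phenol 17 is acetylated (Ac2O, pyridine) to the aryl acetate F3. NBS in MeCN at 0 °C brominates the most activated ring, ring A, ortho to its CH2, to give the bromo acetate F4. K2CO3 in MeOH frees the bromophenol F5. Dearomative ipso-arylation of the phenoxide catalysed by zerovalent palladium (Pd2(dba)3, 2-(dicyclohexylphosphanyl)-2′,4′,6′-triisopropylbiphenyl, K2CO3, dioxane, 100 °C) can form only the C-4a–ring A bond and gives 18, now isolated. BF3·OEt2 in CH2Cl2 then effects the ring expansion to 19.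

Step 6. Hydrogen delivery to the hindered triaryl alkene may be slow or poorly face-selective. The fallback sets out from 11 and comes back at 12. Non-selective hydrogenation that keeps the benzyl ether (H2, 5% Pd/C, Ph2S, EtOAc) gives the racemic ketone. Preparative chromatography on a chiral stationary phase separates 12 from its (10R)-enantiomer F1, which is set aside.

Step 8. Facial selectivity of hydrogen delivery to the exocyclic alkene may be poor if the conformational bias is weak, giving the 5-epimer alongside 17. The fallback sets out from 16 and comes back at 17, replacing substrate control by catalyst control. The alkene isomers of 16 are separated and the major one is reduced with the matched antipode of the cationic iridium N,P complex of step 6 (H2, 50 bar, CH2Cl2), which leaves the benzyl ether in place and gives the benzyl ether F2. Hydrogenolysis (H2, 10% Pd/C, EtOAc–EtOH) then gives 17.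

Further compounds
F1 | step 6 | (10R)-2-(benzyloxy)-10-(3,4-dimethoxyphenyl)-7,8-dimethoxy-10,11-dihydro-5H-dibenzo[a,d][7]annulen-5-one | O=C1c2cc(OC)c(OC)cc2[C@@H](c2ccc(OC)c(OC)c2)Cc2cc(OCc3ccccc3)ccc21
F2 | step 8 | (5S,10S)-2-(benzyloxy)-5-(3,5-dimethoxybenzyl)-10-(3,4-dimethoxyphenyl)-7,8-dimethoxy-10,11-dihydro-5H-dibenzo[a,d][7]annulene | COc1cc(OC)cc(c1)C[C@@H]1c2cc(OC)c(OC)cc2[C@H](c2ccc(OC)c(OC)c2)Cc2cc(OCc3ccccc3)ccc21
F3 | step 9 | (5S,10S)-5-(3,5-dimethoxybenzyl)-10-(3,4-dimethoxyphenyl)-7,8-dimethoxy-10,11-dihydro-5H-dibenzo[a,d][7]annulen-2-yl acetate | COc1cc(OC)cc(c1)C[C@@H]1c2cc(OC)c(OC)cc2[C@H](c2ccc(OC)c(OC)c2)Cc2cc(OC(C)=O)ccc21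
F4 | step 9 | (5S,10S)-5-[(2-bromo-3,5-dimethoxyphenyl)methyl]-10-(3,4-dimethoxyphenyl)-7,8-dimethoxy-10,11-dihydro-5H-dibenzo[a,d][7]annulen-2-yl acetate | COc1cc(OC)c(Br)c(c1)C[C@@H]1c2cc(OC)c(OC)cc2[C@H](c2ccc(OC)c(OC)c2)Cc2cc(OC(C)=O)ccc21
F5 | step 9 | (5S,10S)-5-[(2-bromo-3,5-dimethoxyphenyl)methyl]-10-(3,4-dimethoxyphenyl)-7,8-dimethoxy-10,11-dihydro-5H-dibenzo[a,d][7]annulen-2-ol | COc1cc(OC)c(Br)c(c1)C[C@@H]1c2cc(OC)c(OC)cc2[C@H](c2ccc(OC)c(OC)c2)Cc2cc(O)ccc21
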